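(The numbers in the tables were computed from invented constants, and the scatter is random.)

The amount in a flask at 3.0 h cannot be read from runs that stop at 90.0 min, but a rate can be carried past the last reading.

in all of them: starting material 0.10 M; free catalyst 0.50 mM
- theta: second substrate 0.20 M; partner 0.14 M; run made earlier
- gamma: second substrate 0.20 M; partner 0.23 M; run made earlier
- red: second substrate 0.200 M; partner 0.100 M; time 3.0 h
- violet: second substrate 0.200 M; partner 0.150 M; time 3.0 h

| run | time / min | target / % | catalyst intermediate A / % | uncatalysed product / % | starting material / % |
|---|---|---|---|---|---|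
| theta | 20.0 | 0 | 0 | 19.1 | 80.5 |
| theta | 40.0 | 0.7 | 0.1 | 30.7 | 68.3 |
| theta | 50.0 | 1.7 | 0 | 35.3 | 62.9 |
| theta | 80.0 | 1.7 | 0 | 45.1 | 53.8 |
| theta | 90.0 | 0.6 | 0.5 | 46.2 | 52.3 |
| gamma | 8.00 | 0.6 | 0.5 | 14.2 | 85.2 |
| gamma | 25.0 | 1.2 | 0 | 34.2 | 64.1 |
| gamma | 40.0 | 0.6 | 0.5 | 46.5 | 51.8 |
| gamma | 60.0 | 2.3 | 0 | 56.8 | 41.6 |
| gamma | 90.0 | 1.3 | 0.8 | 65.6 | 32.4 |

(standard deviation of a reading: 0.5 percentage points)

- the numbers in the tables scatter by 0.5 percentage points (one standard deviation)
- a reading or a percentage of target counts all its forms, free or not

* which of these there is most of at the end, counted by the starting material in it, red (uncatalysed product / starting material / target / catalyst intermediate A)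
* which of these there is most of at the end, counted by the starting material in it, violet (uncatalysed product / starting material / target / catalyst intermediate A)
* final amount of the leader among these, as a percentage of the starting material charged, in red
* final amount of the leader among these, as a percentage of the starting material charged, in violet

In logarithms the starting material's own fall drops out, which leaves a pseudo-first-order rate to follow, taken per molar of partner charged. Over the first 40.0 min this specific rate reads 0.0681 M⁻¹ min⁻¹ in theta and 0.0715 M⁻¹ min⁻¹ in gamma, so the two runs nearly coincide although gamma holds 1.64 times theta's partner. Their mean is 0.0698 M⁻¹ min⁻¹, and from there to 90.0 min it is 0.0395 M⁻¹ min⁻¹. That is a slowing by a factor of 1.77 across the 45.0 min between the middles of the two spans, which, read as a steady decay, is a halving every 54.7 min. Back-dated, it starts at 0.0899 M⁻¹ min⁻¹.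

Part of the slowing can be counted. If each uncatalysed product takes one partner, theta's 46.2% slows the rate by a factor of 1.49, less than the 3.13 reckoned by 90.0 min, so a further factor of 2.10 stays unaccounted for in these readings.

Extended at that halving to 3.0 h, the reckoned rate stands at 0.102 of its start, and its sum over the time reaches 6.37 M⁻¹. This is the exposure, the logarithm of charged over remaining starting material per molar of partner charged. Multiplied by the partner charge, with the other charges held as in theta and gamma, it leaves a reckoned 52.9% starting material in red, which leads. It leaves 38.5% in violet, where uncatalysed product leads at about 59.2%, taking the highest target reading off the balance.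

The forecast, slightly lower on both, gives starting material at 52% in red and uncatalysed product at 58% in violet, holding that its apparent constant “tracks time, not conversion”. The flasks give starting material at 53.4% in red and uncatalysed product at 61.5% in violet.

    second substrate + free catalyst ⇌ catalyst intermediate B (K = 63.0 M⁻¹, k = 9.60 M⁻¹ s⁻¹)
    free catalyst + target ⇌ idle complex, settled at all times (K = 32.0 M⁻¹)
    catalyst intermediate B → spent catalyst (k = 1.20 × 10⁻⁴ s⁻¹)
    starting material + partner → uncatalysed product (k = 0.00150 M⁻¹ s⁻¹)
    partner + catalyst intermediate B → free catalyst + second product (k = 0.320 M⁻¹ s⁻¹)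
    starting material + free catalyst ⇌ catalyst intermediate A (K = 10.0 M⁻¹, k = 2.40 M⁻¹ s⁻¹)
    partner + catalyst intermediate A → free catalyst + target (k = 0.110 M⁻¹ s⁻¹)

Red's 53.4% turns back into an exposure of 6.27 M⁻¹, and violet's 37% of starting material into 6.64 M⁻¹, against the 6.37 M⁻¹ carried. In red at 0.643 h, partner's half-life by its step with catalyst intermediate B is 1.8 h, shorter than the 2.3 h of starting material by the uncatalysed step. Red at 3.0 h keeps less of its partner, 14%, than of its starting material, 53%. The neighbour of red charged with 0.17 M of partner gets 33.9% from the exposure and holds 31.5% starting material beside 66.7% of uncatalysed product.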